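**Plan**

- Feature: in the 3,6-dihydro-1,2-dioxine ring the single alkene C4=C5 sits between C3 and C6, and each of these carbons carries one oxygen of the O1–O2 bridge. Opening C4=C5 therefore leaves a vinyl group on C3 and one on C6 that stay connected through the peroxide.
- Cuts, in order: C4=C5 (ring-closing metathesis); C6–O1 (acid-catalysed exchange of an allylic hydroperoxide into a vinyl ketone dimethyl ketal); C3–O2 (SN2 of a masked hydroperoxide on a lactone triflate); the C4=CH2 bond (Wittig) and the C6–hexadecyl bond (alkylation of lithiated methoxyallene).
- Forward: a C5 hydroperoxy ester (seven steps from the lactone, one more for the peroxide reagent) and a C19 ketal (two steps) are joined through O1–C6. The only ring is then closed by metathesis, and C6 is adjusted last.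
- Stereochemistry: C3 (S) arises by inversion of the triflate of (R)-α-hydroxy-γ-butyrolactone. C6 (S) is left open in the acyclic peroxyketal and is set on the ring by acid equilibration in methanol, with chromatographic removal and recycling of the 6R epimer.

Key step: step 12

Remark: the two epimers at the peroxyketal carbon are assumed to be inseparable in the open chain, so compounds 18 and 19 are each the epimer pair and are drawn without a descriptor at that carbon; 2-methoxyprop-2-yl hydroperoxide is not an article of commerce and is made in step 1.

**Route**

Step 1
Reactants: 1 2,3-dimethylbut-2-ene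
Product: 2 2-hydroperoxy-2-methoxypropane (2-methoxyprop-2-yl hydroperoxide)
Conditions: O3, MeOH/CH2Cl2, −78 °C; N2 purge; concentrated cold and kept as a titrated solution
Reagents that add atoms: ozone [O-][O+]=O; methanol CO
Why: Criegee ozonolysis of a tetrasubstituted alkene in methanol delivers one half of the alkene as the α-methoxy hydroperoxide and the other half as acetone; no stereocentre is involved.

Step 2
Reactants: 3 (3R)-3-hydroxyoxolan-2-one [(R)-α-hydroxy-γ-butyrolactone]
Product: 4 (3R)-2-oxooxolan-3-yl trifluoromethanesulfonate
Conditions: Tf2O, 2,6-lutidine, CH2Cl2, −78 → −20 °C; cold aqueous wash, short silica plug, used at once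
Reagents that add atoms: trifluoromethanesulfonic anhydride O=S(=O)(OS(=O)(=O)C(F)(F)F)C(F)(F)F
Why: O-Triflation (sulfonylation of a secondary alcohol) turns the hydroxyl into a leaving group without breaking the C–O bond, so the R configuration is kept.

Step 3
Reactants: 4 (3R)-2-oxooxolan-3-yl trifluoromethanesulfonate; 2 2-hydroperoxy-2-methoxypropane
Product: 6 (3S)-3-[(2-methoxypropan-2-yl)peroxy]oxolan-2-one, via potassium 2-methoxypropane-2-peroxolate 5 (not isolated)
Conditions: 2 (1.5 equiv), KOtBu (1.05 equiv), THF, 0 °C; then 4, −40 → 0 °C; pH 7 buffer quench
Reagents that add atoms: none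
Why: SN2 O-alkylation of a hydroperoxide anion by a secondary α-carbonyl triflate (the peroxide counterpart of the Williamson synthesis) proceeds with inversion and so sets C3 of the target as S from the R alcohol; keeping the hydroperoxide in excess over the base and the temperature low is meant to hold back base-induced fragmentation of the α-peroxy lactone.

Step 4
Reactants: 6 (3S)-3-[(2-methoxypropan-2-yl)peroxy]oxolan-2-one
Product: 7 (3S)-3-[(2-methoxypropan-2-yl)peroxy]oxolan-2-ol (both anomers)
Conditions: DIBAL-H (1.1 equiv), CH2Cl2, −78 °C; MeOH, then aqueous Rochelle salt
Reagents that add atoms: none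
Why: DIBAL-H partial reduction of a γ-lactone stops at the lactol because the aluminium hemiacetal survives at −78 °C, and the hindered, fully alkylated peroxyketal is not attacked by this hydride in the cold; C3 is not involved.

Step 5
Reactants: 7 (3S)-3-[(2-methoxypropan-2-yl)peroxy]oxolan-2-ol
Product: 8 (3S)-3-[(2-methoxypropan-2-yl)peroxy]pent-4-en-1-ol
Conditions: Ph3PCH3Br (3 equiv), KHMDS (2.8 equiv), THF, 0 °C; then 7, −78 → 0 °C; NH4Cl quench
Reagents that add atoms: methyltriphenylphosphonium bromide C[P+](c1ccccc1)(c1ccccc1)c1ccccc1.[Br-]
Why: Wittig methylenation of a lactol, whose ring-opened aldehyde should be trapped by the non-stabilised ylide faster than it enolises in the cold, turns the former lactone carbonyl into the C4=CH2 vinyl group and frees the primary alcohol; peroxyketals tolerate phosphorus ylides, and C3 keeps its configuration because no bond to it is broken.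

Step 6
Reactants: 8 (3S)-3-[(2-methoxypropan-2-yl)peroxy]pent-4-en-1-ol
Product: 10 (3S)-3-[(2-methoxypropan-2-yl)peroxy]pent-4-enoic acid, via aldehyde 9 (not isolated)
Conditions: TEMPO (cat.), NaClO2 (2 equiv), NaOCl (cat.), MeCN/phosphate buffer pH 6.7, 35 °C
Reagents that add atoms: sodium chlorite [Na+].[O-]Cl=O
Why: TEMPO-catalysed oxidation with chlorite as terminal oxidant at buffered pH takes the primary alcohol through the aldehyde to the acid without acid strong enough to hydrolyse the peroxyketal or base strong enough to eliminate the β-peroxy group, and should leave the terminal alkene alone.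

Step 7
Reactants: 10 (3S)-3-[(2-methoxypropan-2-yl)peroxy]pent-4-enoic acid
Product: 11 methyl (3S)-3-[(2-methoxypropan-2-yl)peroxy]pent-4-enoate
Conditions: TMSCHN2, PhMe/MeOH (4:1), 0 °C
Reagents that add atoms: (trimethylsilyl)diazomethane C[Si](C)(C)C=[N+]=[N-]
Why: Esterification with a diazoalkane is neutral and fast, so the β-peroxy acid is methylated without exposure to base that could cause E1cB loss of the peroxide.

Step 8
Reactants: 11 methyl (3S)-3-[(2-methoxypropan-2-yl)peroxy]pent-4-enoate
Product: 12 methyl (3S)-3-hydroperoxypent-4-enoate
Conditions: AcOH/THF/H2O (4:2:1), rt; rapid chromatography, kept cold in solution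
Reagents that add atoms: none
Why: Mild aqueous-acid hydrolysis of the acetone-derived peroxyketal (the standard unmasking of a 2-methoxyprop-2-yl-protected hydroperoxide) releases the secondary allylic hydroperoxide while the methyl ester, the alkene and C3 are unaffected.

Step 9
Reactants: 13 methoxyallene (1-methoxypropa-1,2-diene); 14 1-bromohexadecane
Product: 16 3-methoxynonadeca-1,2-diene, via 1-lithio-1-methoxyallene 15 (not isolated)
Conditions: n-BuLi, THF, −40 °C; then 14, −40 °C → rt; stored over K2CO3
Reagents that add atoms: none
Why: α-Lithiation of methoxyallene at the oxygen-bearing carbon followed by SN2 alkylation with a primary bromide is the standard entry to 1-alkyl-1-alkoxyallenes and puts the hexadecyl chain on the future C6.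

Step 10
Reactants: 16 3-methoxynonadeca-1,2-diene
Product: 17 3,3-dimethoxynonadec-1-ene
Conditions: MeOH, PPTS (cat.), 0 °C; Et3N quench; basic alumina
Reagents that add atoms: methanol CO
Why: Acid-catalysed addition of an alcohol to an alkoxyallene: protonation of the central allene carbon gives the 1-methoxyallyl oxocarbenium ion, which methanol captures at the oxygen-bearing carbon under kinetic control, so the vinyl ketone dimethyl ketal is reached without passing through the enone and its conjugate-addition chemistry.

Step 11
Reactants: 12 methyl (3S)-3-hydroperoxypent-4-enoate; 17 3,3-dimethoxynonadec-1-ene (2 equiv)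
Product: 18 methyl (3S)-3-[(3-methoxynonadec-1-en-3-yl)peroxy]pent-4-enoate (both epimers at the peroxyketal carbon)
Conditions: PPTS (cat.), 5 Å MS, CH2Cl2, 0 °C → rt; Et3N quench; Et3N-washed silica
Reagents that add atoms: none
Why: Acid-catalysed ketal exchange (transperoxyketalisation): PPTS ionises one methoxy group of the allylic ketal, the hydroperoxide O–H adds to the oxocarbenium carbon and the sieves take up the methanol released; the new stereocentre at the peroxyketal carbon is not controlled, since the remote C3 centre cannot bias the faces of the planar cation, so both epimers are expected in comparable amounts and are carried on together.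

Step 12
Reactants: 18 methyl (3S)-3-[(3-methoxynonadec-1-en-3-yl)peroxy]pent-4-enoate (both epimers at the peroxyketal carbon)
Product: 19 methyl 2-[(3S)-6-hexadecyl-6-methoxy-3,6-dihydro-1,2-dioxin-3-yl]acetate (both C6 epimers)
Conditions: (H2IMes)(PCy3)Cl2Ru=CHPh (5–10 mol%), CH2Cl2 (5 mM), 40 °C; ethyl vinyl ether quench; Et3N-washed silica
Reagents that add atoms: none
Why: Ring-closing olefin metathesis: the Ru benzylidene exchanges onto the unhindered vinyl group at C3, the resulting alkylidene adds across the vinyl group on the fully substituted peroxyketal carbon to a ruthenacyclobutane, and cycloreversion releases ethene and the C4=C5 bond. The closest known reaction type is RCM of heteroatom-tethered 1,7-dienes to six-membered allylic heterocycles (mixed acrolein acetals to 2-alkoxy-3,6-dihydropyrans), run with Ru carbenes that tolerate dialkyl peroxides. The one ring formed, the six-membered 1,2-dioxine, closes by intramolecular [2+2]/retro-[2+2] with the new alkene endocyclic and necessarily Z. No stereocentre is created: C3 comes from step 3 and no bond to the peroxyketal carbon is touched, so each epimer of 18 maps onto one C6 epimer of 19. The selectivity needed is chemoselectivity for the two terminal alkenes over the O–O bond and the ionisable allylic peroxyketal; it is secured because the peroxide is a hindered, fully alkylated dialkyl peroxide with no O–H, the medium is neutral, and high dilution with loss of ethene favours the six-membered ring over oligomers.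

Step 13
Reactants: 19 methyl 2-[(3S)-6-hexadecyl-6-methoxy-3,6-dihydro-1,2-dioxin-3-yl]acetate (both C6 epimers)
Product: 20 methyl 2-[(3S,6S)-6-hexadecyl-6-methoxy-3,6-dihydro-1,2-dioxin-3-yl]acetate (6-epi-chondrillin; target)
Conditions: PPTS (cat.), MeOH, rt; Et3N quench; chromatography; recovered 6R epimer resubmitted
Reagents that add atoms: methanol CO
Why: Acid-catalysed equilibration of a cyclic peroxyketal (anomerisation): reversible ionisation of the C6–OMe bond to the ring peroxy-oxocarbenium ion and recapture by solvent methanol sets C6 under thermodynamic control; the 6S isomer is expected to be favoured because it alone can place the methoxy group pseudoaxial (anomeric stabilisation by O1) with both carbon chains pseudoequatorial, the minor 6R isomer is removed by chromatography, and C3 and the methyl ester are unchanged in methanol.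

**Compound list**

1 | 2,3-dimethylbut-2-ene | CC(C)=C(C)C | starting material
2 | 2-hydroperoxy-2-methoxypropane | COC(C)(C)OO | intermediate
3 | (3R)-3-hydroxyoxolan-2-one | O[C@@H]1CCOC1=O | starting material
4 | (3R)-2-oxooxolan-3-yl trifluoromethanesulfonate | O=S(=O)(O[C@@H]1CCOC1=O)C(F)(F)F | intermediate
5 | potassium 2-methoxypropane-2-peroxolate (not isolated) | [K+].[O-]OC(C)(C)OC | intermediate
6 | (3S)-3-[(2-methoxypropan-2-yl)peroxy]oxolan-2-one | COC(C)(C)OO[C@H]1CCOC1=O | intermediate
7 | (3S)-3-[(2-methoxypropan-2-yl)peroxy]oxolan-2-ol (both anomers) | COC(C)(C)OO[C@H]1CCOC1O | intermediate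
8 | (3S)-3-[(2-methoxypropan-2-yl)peroxy]pent-4-en-1-ol | C=C[C@H](CCO)OOC(C)(C)OC | intermediate
9 | (3S)-3-[(2-methoxypropan-2-yl)peroxy]pent-4-enal (not isolated) | C=C[C@H](CC=O)OOC(C)(C)OC | intermediate
10 | (3S)-3-[(2-methoxypropan-2-yl)peroxy]pent-4-enoic acid | C=C[C@H](CC(=O)O)OOC(C)(C)OC | intermediate
11 | methyl (3S)-3-[(2-methoxypropan-2-yl)peroxy]pent-4-enoate | C=C[C@H](CC(=O)OC)OOC(C)(C)OC | intermediate
12 | methyl (3S)-3-hydroperoxypent-4-enoate | C=C[C@H](CC(=O)OC)OO | intermediate
13 | methoxyallene (1-methoxypropa-1,2-diene) | COC=C=C | starting material
14 | 1-bromohexadecane | CCCCCCCCCCCCCCCCBr | starting material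
15 | 1-lithio-1-methoxyallene (not isolated) | [Li]C(OC)=C=C | intermediate
16 | 3-methoxynonadeca-1,2-diene | CCCCCCCCCCCCCCCCC(OC)=C=C | intermediate
17 | 3,3-dimethoxynonadec-1-ene | CCCCCCCCCCCCCCCCC(OC)(OC)C=C | intermediate
18 | methyl (3S)-3-[(3-methoxynonadec-1-en-3-yl)peroxy]pent-4-enoate (both epimers at the peroxyketal carbon) | CCCCCCCCCCCCCCCCC(OO[C@@H](CC(=O)OC)C=C)(OC)C=C | intermediate
19 | methyl 2-[(3S)-6-hexadecyl-6-methoxy-3,6-dihydro-1,2-dioxin-3-yl]acetate (both C6 epimers) | CCCCCCCCCCCCCCCCC1(OC)C=C[C@H](CC(=O)OC)OO1 | intermediate
20 | methyl 2-[(3S,6S)-6-hexadecyl-6-methoxy-3,6-dihydro-1,2-dioxin-3-yl]acetate (6-epi-chondrillin) | CCCCCCCCCCCCCCCC[C@@]1(OC)C=C[C@H](CC(=O)OC)OO1 | target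

**Count and risks**

Total: 13 steps. Longest linear sequence: 10 steps (steps 2–8 and 11–13, from lactone 3; the chain from alkene 1 through steps 1, 3–8 and 11–13 is equally long).

Steps most likely to fail:

1. Step 3. The peroxide anion may remove the acidic α-proton of the α-peroxy lactone as it forms, so that O–O fragmentation of the enolate (Kornblum–DeLaMare) or E2 loss of triflate outruns substitution. The fallback replaces anion alkylation by neutral peroxide transfer from tin. It sets out from 2 and 4: hydroperoxide 2 is condensed with bis(tributyltin) oxide (benzene, 4 Å MS) to tributyl[(2-methoxypropan-2-yl)peroxy]stannane F1. This is alkylated by triflate 4 in CH2Cl2 (−20 °C → rt) with inversion, as organotin peroxides are by alkyl triflates, so that no base is present at any time. It comes back to the route at 6.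

2. Step 5. Opening of the lactol needs the alkoxide and an excess of ylide, and the transient α-peroxy aldehyde may be deprotonated by the ylide faster than it is olefinated, ending in O–O cleavage or loss of configuration at C3. The fallback replaces the stoichiometric basic ylide by catalytic methylenation under neutral conditions. It sets out from 7: RhCl(PPh3)3 (cat.), TMSCHN2, PPh3 and 2-propanol in THF at rt generate the phosphorane only in low stationary concentration, and the aldehyde tautomer is olefinated without free base. It comes back to the route at 8 and makes no new compound.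

3. Step 11. The exchange is an equilibrium that liberates methanol, so incomplete conversion and back-exchange of the product by the methanol released may erode the mixed peroxyketal. The fallback replaces exchange by irreversible addition. It sets out from 12 and allene 16, bypassing 17: PPTS (cat.) in CH2Cl2 at 0 °C adds the O–H of 12 across the enol-ether double bond of 16 through the same oxocarbenium ion without any methanol being formed, in the way hydroperoxides add to 2-methoxypropene and alcohols add to alkoxyallenes. It comes back to the route at 18 and makes no new compound.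

**Further compounds**

F1 | step 3 | tributyl[(2-methoxypropan-2-yl)peroxy]stannane | CCCC[Sn](CCCC)(CCCC)OOC(C)(C)OC
F0 | step 5 | none | none
F0 | step 11 | none | none
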